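**Retrosynthetic overview** (unprimed locants: flavanone unit; primed: flavan unit)
1. The last ring, the dihydrofuran ketal (O7′–C2), is closed by silyl-triflate-triggered addition of the 7′-OH to C2 of a 3-(flavan-8′-yl)flavone; the C3–C8′ axis fixes C2, and C3–H follows by protonation of the enol ether. Hydrogenolysis then ends the route.
2. The hindered C3–C8′ bond comes from an atroposelective Suzuki–Miyaura union of 3-bromo-tri-O-benzylapigenin with a flavan-8′-boronate; the chromone ring is bought as apigenin.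
3. The flavan pyran ring is made in one flask from a 2-fluoro-4,6-dialkoxybenzyl Grignard reagent and (S)-4-benzyloxystyrene oxide: C4′–C3′ by epoxide opening, O1′–C8a′ by SNAr of the C2′ alkoxide.
4. Enabling feature: in the benzo ring of the flavan, C8a′ is ortho to C4a′ (which carries the benzylic C4′) and meta to both oxygenated carbons C5′ and C7′. A C8a′–F bond is therefore inductively activated and not mesomerically deactivated toward the alkoxide that the C–C bond formation itself creates.
5. Ring order: flavan pyran ring (step 7), then dihydrofuran ketal ring (step 14); the C3–C8′ union (step 12) lies between them.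

Key step: step 7

Assumption: the cis-fused ketone ketal is taken to be kinetically stable but less stable than its ring-opened 3-arylflavone and 3-aroylbenzofuran isomers, so it is formed under kinetic control and kept from strong acid and base; the C3–C8′ axis of the 3-(flavan-8′-yl)flavones is taken to be configurationally stable below about 80 °C.

**Route**

Step 1
Reactants: 1 5-fluorobenzene-1,3-diol
Product: 2 2-fluoro-4,6-dihydroxybenzaldehyde
Conditions: POCl3, DMF, MeCN, −15 °C → rt; then H2O, 50 °C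
Reagents that add atoms: N,N-dimethylformamide, CN(C)C=O; water, O
Why: Vilsmeier–Haack formylation, expected para to one OH and ortho to the other (and to F) and not at the doubly flanked carbon between the two OH groups, as with 5-substituted resorcinols.

Step 2
Reactants: 2 2-fluoro-4,6-dihydroxybenzaldehyde
Product: 3 2-fluoro-4,6-bis(methoxymethoxy)benzaldehyde
Conditions: NaH, MOMCl, DMF, 0 °C → rt
Reagents that add atoms: chloromethyl methyl ether, COCCl
Why: Williamson-type O-alkylation of both phenoxides; NaH also breaks the OH···O=C chelate of the ortho phenol.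

Step 3
Reactants: 3 2-fluoro-4,6-bis(methoxymethoxy)benzaldehyde
Product: 4 [2-fluoro-4,6-bis(methoxymethoxy)phenyl]methanol
Conditions: NaBH4, MeOH/THF, 0 °C
Reagents that add atoms: none
Why: Borohydride reduction of the aldehyde; acetals and aryl fluoride are inert.

Step 4
Reactants: 4 [2-fluoro-4,6-bis(methoxymethoxy)phenyl]methanol
Product: 5 2-(chloromethyl)-1-fluoro-3,5-bis(methoxymethoxy)benzene
Conditions: PPh3, N-chlorosuccinimide, THF, 0 °C → rt; used at once
Reagents that add atoms: N-chlorosuccinimide, O=C1CCC(=O)N1Cl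
Why: Appel-type chlorination through the alkoxyphosphonium salt under neutral conditions that spare the acetals.

Step 5
Reactants: 6 1-[4-(benzyloxy)phenyl]-2-bromoethan-1-one
Product: 7 (1S)-1-[4-(benzyloxy)phenyl]-2-bromoethan-1-ol
Conditions: BH3·SMe2, (S)-2-methyl-CBS-oxazaborolidine [(S)-tetrahydro-1-methyl-3,3-diphenyl-1H,3H-pyrrolo[1,2-c][1,3,2]oxazaborole] (10 mol %), THF, 0 °C
Reagents that add atoms: none
Why: Corey–Bakshi–Shibata reduction; with the aryl group as the large substituent the (S)-catalyst should deliver hydride to the face that gives the (S)-bromohydrin.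

Step 6
Reactants: 7 (1S)-1-[4-(benzyloxy)phenyl]-2-bromoethan-1-ol
Product: 8 (2S)-2-[4-(benzyloxy)phenyl]oxirane
Conditions: K2CO3, MeOH, rt
Reagents that add atoms: none
Why: Intramolecular Williamson closure at the CH2Br carbon; the stereocentre is not touched.

Step 7
Reactants: 5 2-(chloromethyl)-1-fluoro-3,5-bis(methoxymethoxy)benzene; 8 (2S)-2-[4-(benzyloxy)phenyl]oxirane
Product: 11 (2R)-2-[4-(benzyloxy)phenyl]-5,7-bis(methoxymethoxy)chromane, via benzylic Grignard reagent 9 (not isolated), via chloromagnesium alkoxide 10 (not isolated)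
Conditions: Mg, THF, 0 °C; then 8, CuBr·SMe2 (10 mol %), THF, −40 → 0 °C; then KOtBu, DMPU, 80 °C (one flask)
Reagents that add atoms: none
Why: Magnesium insertion into the benzylic C–Cl bond gives 9, which under copper catalysis opens epoxide 8 by SN2 attack at the unsubstituted CH2 carbon (C4′–C3′) and so releases the C2′ alkoxide 10; after exchange to the potassium alkoxide in a dipolar medium this oxygen displaces fluoride at C8a′ by addition–elimination (O1′–C8a′). The closest known reaction types are the copper-catalysed opening of aryl oxiranes by Grignard reagents and the base-mediated cyclisation of 3-(2-fluoroaryl)propan-1-ols to chromans, here run in one flask. The pyran ring closes in the 6-exo-trig mode, the oxygen attacking C8a′ with the C8a′=C8′ π bond outside the new ring and passing through an anionic σ-complex. No new stereocentre is made: C2′ comes from the epoxide with its C–O bond unbroken, so the (S)-epoxide gives the (2′R)-flavan by a change of CIP priorities only. The step needs regioselective opening at the CH2 terminus, which the soft copper-bound benzylic nucleophile at low temperature should secure. It also needs O-arylation only at C8a′, secured because fluoride is the sole leaving group and sits meta to both alkoxy groups, whose inductive pull stabilises the σ-complex while their lone pairs cannot reach the attacked carbon.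

Step 8
Reactants: 11 (2R)-2-[4-(benzyloxy)phenyl]-5,7-bis(methoxymethoxy)chromane
Product: 12 (2R)-2-[4-(benzyloxy)phenyl]-8-bromo-5,7-bis(methoxymethoxy)chromane
Conditions: N-bromosuccinimide, CH2Cl2, −78 → 0 °C
Reagents that add atoms: N-bromosuccinimide, O=C1CCC(=O)N1Br
Why: Electrophilic aromatic bromination, expected at C8 (between O7 and the ring oxygen) in preference to C6 (between two acetal ethers), as in the C8 halogenation of 5,7-di-O-alkyl flavans.

Step 9
Reactants: 12 (2R)-2-[4-(benzyloxy)phenyl]-8-bromo-5,7-bis(methoxymethoxy)chromane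
Product: 14 (2R)-2-[4-(benzyloxy)phenyl]-5,7-bis(methoxymethoxy)-8-(4,4,5,5-tetramethyl-1,3,2-dioxaborolan-2-yl)chromane, via 8-lithioflavan 13 (not isolated)
Conditions: n-BuLi, THF, −78 °C; then 2-isopropoxy-4,4,5,5-tetramethyl-1,3,2-dioxaborolane, −78 °C → rt
Reagents that add atoms: 2-isopropoxy-4,4,5,5-tetramethyl-1,3,2-dioxaborolane, CC(C)OB1OC(C)(C)C(C)(C)O1
Why: Bromine–lithium exchange followed by borylation of the doubly ortho-oxygen-stabilised aryllithium.

Step 10
Reactants: 15 apigenin [5,7-dihydroxy-2-(4-hydroxyphenyl)-4H-chromen-4-one]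
Product: 16 5,7-bis(benzyloxy)-2-[4-(benzyloxy)phenyl]-4H-chromen-4-one
Conditions: BnBr, K2CO3, DMF, 80 °C
Reagents that add atoms: benzyl bromide, BrCc1ccccc1
Why: Williamson benzylation; heating is needed to alkylate the chelated 5-OH.

Step 11
Reactants: 16 5,7-bis(benzyloxy)-2-[4-(benzyloxy)phenyl]-4H-chromen-4-one
Product: 18 5,7-bis(benzyloxy)-2-[4-(benzyloxy)phenyl]-3-bromo-4H-chromen-4-one, via 3-lithioflavone 17 (not isolated)
Conditions: LiN(iPr)2, THF, −78 °C; then Br2, −78 °C
Reagents that add atoms: bromine, BrBr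
Why: Carbonyl-directed C3 lithiation of the flavone and trapping with electrophilic bromine.

Step 12
Reactants: 14 (2R)-2-[4-(benzyloxy)phenyl]-5,7-bis(methoxymethoxy)-8-(4,4,5,5-tetramethyl-1,3,2-dioxaborolan-2-yl)chromane; 18 5,7-bis(benzyloxy)-2-[4-(benzyloxy)phenyl]-3-bromo-4H-chromen-4-one
Product: 19 (aS)-5,7-bis(benzyloxy)-2-[4-(benzyloxy)phenyl]-3-{(2R)-2-[4-(benzyloxy)phenyl]-5,7-bis(methoxymethoxy)chroman-8-yl}-4H-chromen-4-one (P helicity about C3–C8′; O7′ lies over the Si face of C2)
Conditions: Pd(OAc)2 (5 mol %), 2-(dicyclohexylphosphino)-2′-(dimethylamino)-1,1′-binaphthyl (ligand hand to be matched to the aS axis), K3PO4, toluene/H2O, 60 °C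
Reagents that add atoms: none
Why: Atroposelective Suzuki–Miyaura coupling of two di-ortho-substituted partners, the chiral monophosphine setting the new C3–C8′ axis; the two atropisomers are diastereomers because of C2′, so a minor one can be removed by chromatography.

Step 13
Reactants: 19 (aS)-bis(methoxymethyl) ether
Product: 20 (aS)-5,7-bis(benzyloxy)-2-[4-(benzyloxy)phenyl]-3-{(2R)-2-[4-(benzyloxy)phenyl]-5,7-dihydroxychroman-8-yl}-4H-chromen-4-one
Conditions: HCl (1.25 M in MeOH), THF, 40 °C
Reagents that add atoms: none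
Why: Acid-catalysed transacetalisation of both methoxymethyl ethers to methanol; benzyl ethers, flavone and axis should be unaffected.

Step 14
Reactants: 20 (aS)-3-(5′,7′-dihydroxyflavan-8′-yl)flavone
Product: 23 (2S,3S)-5,7-bis(benzyloxy)-2-[4-(benzyloxy)phenyl]chroman-4-one whose C2 is bonded to O7′ and whose C3 is bonded to C8′ of (2′R)-2′-[4-(benzyloxy)phenyl]-5′-hydroxychromane (cis-fused ketone ketal), via silyloxyflavylium triflate 21 (not isolated), via silyl enol ether ketal 22 (not isolated)
Conditions: Me3SiOTf (1.1 equiv), CH2Cl2, −78 → −40 °C; 2,6-di-tert-butyl-4-methylpyridine, −78 °C; then Bu4NF/AcOH (1:2), THF, −78 → 0 °C (one flask)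
Reagents that add atoms: none
Why: Proposed new method: the pyranone carbonyl, the most Lewis-basic oxygen of 20, should be silylated to the 4-silyloxyflavylium ion 21, whose C2=O1+ oxocarbenium is attacked in the 5-exo-trig mode by the 7′-OH that the (aS) axis holds over the Si face of C2 (axis-to-centre transfer, S ketal carbon), the hindered pyridine taking the proton so that closure is driven by Si–O bond formation and not by the flavone–ketal equilibrium; buffered fluoride then frees the enol(ate) of 22, which should be protonated at C3 on the only accessible exo face (cis fusion, 3S) faster than it can expel an aryloxide; closest known reaction types are C2 addition of nucleophiles to 4-silyloxybenzopyrylium triflates made from chromones and silyl triflates, and ring closure of flavylium ions by phenols to aryl ketals.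

Step 15
Reactants: 23 tetra-O-benzyl ketone ketal
Product: 24 target: (2S,3S)-5,7-dihydroxy-2-(4-hydroxyphenyl)chroman-4-one, C2–O7′ and C3–C8′ linked to (2′R)-5′-hydroxy-2′-(4-hydroxyphenyl)chromane
Conditions: H2 (1 atm), Pd(OH)2/C, EtOAc/MeOH, rt
Reagents that add atoms: none
Why: Hydrogenolysis of the four benzyl ethers under neutral conditions, which should leave the ketal, the ketone and all three stereocentres untouched.

**Compound list**
1 | 5-fluorobenzene-1,3-diol | Oc1cc(O)cc(F)c1 | starting material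
2 | 2-fluoro-4,6-dihydroxybenzaldehyde | O=Cc1c(F)cc(O)cc1O | intermediate
3 | 2-fluoro-4,6-bis(methoxymethoxy)benzaldehyde | O=Cc1c(F)cc(OCOC)cc1OCOC | intermediate
4 | [2-fluoro-4,6-bis(methoxymethoxy)phenyl]methanol | OCc1c(F)cc(OCOC)cc1OCOC | intermediate
5 | 2-(chloromethyl)-1-fluoro-3,5-bis(methoxymethoxy)benzene | ClCc1c(F)cc(OCOC)cc1OCOC | intermediate
6 | 1-[4-(benzyloxy)phenyl]-2-bromoethan-1-one | O=C(CBr)c1ccc(OCc2ccccc2)cc1 | starting material
7 | (1S)-1-[4-(benzyloxy)phenyl]-2-bromoethan-1-ol | O[C@@H](c1ccc(OCc2ccccc2)cc1)CBr | intermediate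
8 | (2S)-2-[4-(benzyloxy)phenyl]oxirane | O1[C@@H](c2ccc(OCc3ccccc3)cc2)C1 | intermediate
9 | [2-fluoro-4,6-bis(methoxymethoxy)benzyl]magnesium chloride | Cl[Mg]Cc1c(F)cc(OCOC)cc1OCOC | intermediate (not isolated)
10 | chloromagnesium (1R)-1-[4-(benzyloxy)phenyl]-3-[2-fluoro-4,6-bis(methoxymethoxy)phenyl]propan-1-olate | Cl[Mg]O[C@@H](c1ccc(OCc2ccccc2)cc1)CCc1c(F)cc(OCOC)cc1OCOC | intermediate (not isolated)
11 | (2R)-2-[4-(benzyloxy)phenyl]-5,7-bis(methoxymethoxy)chromane | COCOc1cc(OCOC)c2c(c1)O[C@@H](c1ccc(OCc3ccccc3)cc1)CC2 | intermediate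
12 | (2R)-2-[4-(benzyloxy)phenyl]-8-bromo-5,7-bis(methoxymethoxy)chromane | COCOc1cc(OCOC)c2c(c1Br)O[C@@H](c1ccc(OCc3ccccc3)cc1)CC2 | intermediate
13 | (2R)-2-[4-(benzyloxy)phenyl]-5,7-bis(methoxymethoxy)chroman-8-yllithium | COCOc1cc(OCOC)c2c(c1[Li])O[C@@H](c1ccc(OCc3ccccc3)cc1)CC2 | intermediate (not isolated)
14 | (2R)-2-[4-(benzyloxy)phenyl]-5,7-bis(methoxymethoxy)-8-(4,4,5,5-tetramethyl-1,3,2-dioxaborolan-2-yl)chromane | COCOc1cc(OCOC)c2c(c1B4OC(C)(C)C(C)(C)O4)O[C@@H](c1ccc(OCc3ccccc3)cc1)CC2 | intermediate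
15 | apigenin | O=c1cc(-c2ccc(O)cc2)oc2cc(O)cc(O)c12 | starting material
16 | 5,7-bis(benzyloxy)-2-[4-(benzyloxy)phenyl]-4H-chromen-4-one | O=c1cc(-c2ccc(OCc3ccccc3)cc2)oc2cc(OCc3ccccc3)cc(OCc3ccccc3)c12 | intermediate
17 | 3-lithio-5,7-bis(benzyloxy)-2-[4-(benzyloxy)phenyl]-4H-chromen-4-one | O=c1c([Li])c(-c2ccc(OCc3ccccc3)cc2)oc2cc(OCc3ccccc3)cc(OCc3ccccc3)c12 | intermediate (not isolated)
18 | 5,7-bis(benzyloxy)-2-[4-(benzyloxy)phenyl]-3-bromo-4H-chromen-4-one | O=c1c(Br)c(-c2ccc(OCc3ccccc3)cc2)oc2cc(OCc3ccccc3)cc(OCc3ccccc3)c12 | intermediate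
19 | (aS)-5,7-bis(benzyloxy)-2-[4-(benzyloxy)phenyl]-3-{(2R)-2-[4-(benzyloxy)phenyl]-5,7-bis(methoxymethoxy)chroman-8-yl}-4H-chromen-4-one (axis given in the name only) | O=c1c(-c2c(OCOC)cc(OCOC)c3c2O[C@@H](c2ccc(OCc4ccccc4)cc2)CC3)c(-c2ccc(OCc3ccccc3)cc2)oc2cc(OCc3ccccc3)cc(OCc3ccccc3)c12 | intermediate
20 | (aS)-5,7-bis(benzyloxy)-2-[4-(benzyloxy)phenyl]-3-{(2R)-2-[4-(benzyloxy)phenyl]-5,7-dihydroxychroman-8-yl}-4H-chromen-4-one (axis given in the name only) | O=c1c(-c2c(O)cc(O)c3c2O[C@@H](c2ccc(OCc4ccccc4)cc2)CC3)c(-c2ccc(OCc3ccccc3)cc2)oc2cc(OCc3ccccc3)cc(OCc3ccccc3)c12 | intermediate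
21 | (aS)-4-(trimethylsilyloxy)chromenylium triflate of 20 | C[Si](C)(C)Oc1c(-c2c(O)cc(O)c3c2O[C@@H](c2ccc(OCc4ccccc4)cc2)CC3)c(-c2ccc(OCc3ccccc3)cc2)[o+]c2cc(OCc3ccccc3)cc(OCc3ccccc3)c12.[O-]S(=O)(=O)C(F)(F)F | intermediate (not isolated)
22 | trimethylsilyl enol ether of 23 (C3=C4–OSiMe3; ketal carbon R by CIP, same spatial arrangement as 2S in 23; flavan C2′ R) | C[Si](C)(C)OC=1c2c(OCc3ccccc3)cc(OCc3ccccc3)cc2O[C@@]2(c3ccc(OCc5ccccc5)cc3)Oc3cc(O)c4c(c3C=12)O[C@@H](c1ccc(OCc3ccccc3)cc1)CC4 | intermediate (not isolated)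
23 | (2S,3S,2′R)-tetra-O-benzyl ketone ketal (5,7,4″-tri-O-benzyl on the flavanone unit, 4‴-O-benzyl on the flavan unit, 5′-OH free) | O=C1c2c(OCc3ccccc3)cc(OCc3ccccc3)cc2O[C@@]2(c3ccc(OCc5ccccc5)cc3)Oc3cc(O)c4c(c3[C@@H]12)O[C@@H](c1ccc(OCc3ccccc3)cc1)CC4 | intermediate
24 | (2S,3S,2′R)-target, CNP0179743.1 | O=C1c2c(O)cc(O)cc2O[C@@]2(c3ccc(O)cc3)Oc3cc(O)c4c(c3[C@@H]12)O[C@@H](c1ccc(O)cc1)CC4 | target

**Step count and risks**

Total step count: 15
Longest linear sequence: 11 steps (steps 1–4, 7–9, 12–15)

Steps most likely to fail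

1. Step 14 (proposed new method). The silyl triflate may silylate the 7′-OH instead of the carbonyl oxygen, or the enolate freed on desilylation may expel an aryloxide and return the flavone. Fallback: set out from 19 and O-methylate the pyranone carbonyl with MeOTf to the 4-methoxyflavylium triflate F1, which is stable in acid. Methanolic HCl then removes both acetal groups, and buffering with NaHCO3 lets the 7′-phenol add to C2 of the cation (the phenol-to-flavylium ring closure known from aryl ketal work) to give the methyl enol ether ketal F2. Mild hydrolysis of the enol ether with oxalic acid on wet silica comes back to the route at 23.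

2. Step 12. Transmetalation at the di-ortho-alkoxy boronate may be slow and lose out to protodeboronation, and the ligand may control the axis poorly. Fallback: set out from 12 and 16, lithiate 16 at C3 (via 17) and transmetalate with ZnCl2 to the 3-flavonylzinc chloride F3. Negishi coupling with bromide 12 under Pd2(dba)3 and 2-dicyclohexylphosphino-2′,6′-diisopropoxybiphenyl gives both atropisomers without ligand control. These are diastereomers and are separated by chromatography; the (aR)-atropisomer F4 is re-equilibrated by heating in o-dichlorobenzene and recycled, and the (aS)-isomer comes back to the route at 19.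

3. Step 7. The benzylic nucleophile may attack the benzylic epoxide carbon, magnesium salts may rearrange the electron-rich aryl oxirane to an arylacetaldehyde, and Wurtz homocoupling may compete during magnesium insertion. Fallback: set out from 5 and alkylate the lithium enolate of 1-[4-(benzyloxy)phenyl]ethan-1-one with it to give the ketone F5. Corey–Bakshi–Shibata reduction with the (S)-catalyst gives the (1R)-alcohol F6, and KOtBu in DMPU closes the ring by the same SNAr to come back to the route at 11.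

**Further compounds**
F1 | step 14 | (aS)-5,7-bis(benzyloxy)-2-[4-(benzyloxy)phenyl]-3-{(2R)-2-[4-(benzyloxy)phenyl]-5,7-bis(methoxymethoxy)chroman-8-yl}-4-methoxychromenylium triflate | COc1c(-c2c(OCOC)cc(OCOC)c3c2O[C@@H](c2ccc(OCc4ccccc4)cc2)CC3)c(-c2ccc(OCc3ccccc3)cc2)[o+]c2cc(OCc3ccccc3)cc(OCc3ccccc3)c12.[O-]S(=O)(=O)C(F)(F)F
F2 | step 14 | methyl enol ether of 23 (C3=C4–OMe; same spatial arrangement at the ketal carbon as in 23; flavan C2′ R) | COC=1c2c(OCc3ccccc3)cc(OCc3ccccc3)cc2O[C@@]2(c3ccc(OCc5ccccc5)cc3)Oc3cc(O)c4c(c3C=12)O[C@@H](c1ccc(OCc3ccccc3)cc1)CC4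
F3 | step 12 | {5,7-bis(benzyloxy)-2-[4-(benzyloxy)phenyl]-4-oxo-4H-chromen-3-yl}zinc chloride | O=c1c([Zn]Cl)c(-c2ccc(OCc3ccccc3)cc2)oc2cc(OCc3ccccc3)cc(OCc3ccccc3)c12
F4 | step 12 | (aR)-atropisomer of 19 (axis given in the name only) | O=c1c(-c2c(OCOC)cc(OCOC)c3c2O[C@@H](c2ccc(OCc4ccccc4)cc2)CC3)c(-c2ccc(OCc3ccccc3)cc2)oc2cc(OCc3ccccc3)cc(OCc3ccccc3)c12
F5 | step 7 | 1-[4-(benzyloxy)phenyl]-3-[2-fluoro-4,6-bis(methoxymethoxy)phenyl]propan-1-one | O=C(CCc1c(F)cc(OCOC)cc1OCOC)c1ccc(OCc2ccccc2)cc1
F6 | step 7 | (1R)-1-[4-(benzyloxy)phenyl]-3-[2-fluoro-4,6-bis(methoxymethoxy)phenyl]propan-1-ol | O[C@@H](c1ccc(OCc2ccccc2)cc1)CCc1c(F)cc(OCOC)cc1OCOC
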